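**Retrosynthetic overview**
- The two benzyl ethers of the glyceryl arm and the C7 silyl ether come off last. No ring is formed at any stage: ring A and ring B are bought as a bromoguaiacol and an allylsyringol.
- Key disconnection: C8 carries the ring B aryloxy oxygen and the C9 hydroxymethyl group next to the C7 carbinol on ring A. C8–C9 is therefore traced back to a 1-aryloxyvinyl group (C8=C9), and the 3-hydroxypropyl chain of ring B to its allyl group. One double hydroboration–oxidation adds H to C8 and OH to C9 and to the chain end, with (S)-C7 steering C8 to R.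
- The 1-aryloxyvinyl group comes from methylenation of the carbonyl group of an aryl (S)-O-silylmandelate, the ester of the ring B phenol.
- C7 is set by asymmetric transfer hydrogenation of a ring A aryl glyoxylate, made from the ring A aryl bromide (Mitsunobu ether of glycerol 1,3-dibenzyl ether) and diethyl oxalate.

Key step: step 8

Assumption: C7, C8 and C9 denote the benzylic carbinol carbon, the aryloxy-bearing methine and the hydroxymethyl carbon; the target is the erythro (7S,8R) isomer, and the glyceryl carbon with two identical CH2OH arms is not stereogenic.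

**Step 1**
Reactants: 1 4-bromo-2-methoxyphenol; 2 1,3-dibenzyloxypropan-2-ol
Product: 3 4-bromo-1-(1,3-dibenzyloxypropan-2-yloxy)-2-methoxybenzene
Conditions: PPh3, DIAD, THF, 0 °C → 45 °C
Reagents that add atoms: none
Why: Mitsunobu etherification of an acidic phenol with a secondary alcohol whose carbinol carbon is not stereogenic, so the inversion has no consequence and the aryl bromide and benzyl ethers are untouched.

**Step 2**
Reactants: 3 4-bromo-1-(1,3-dibenzyloxypropan-2-yloxy)-2-methoxybenzene; 4 diethyl oxalate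
Product: 6 ethyl 2-[4-(1,3-dibenzyloxypropan-2-yloxy)-3-methoxyphenyl]-2-oxoacetate, via arylmagnesium bromide 5 (not isolated)
Conditions: Mg turnings, I2 (cat.), THF, 45 °C; then added to 4 (2.5 equiv), THF, −78 °C; 1 M HCl quench
Reagents that add atoms: none
Why: Grignard acylation with inverse addition to excess oxalate at −78 °C, where the tetrahedral magnesium alkoxide persists until the acidic quench, so that a single addition to give the α-keto ester is expected.

**Step 3**
Reactants: 6 ethyl 2-[4-(1,3-dibenzyloxypropan-2-yloxy)-3-methoxyphenyl]-2-oxoacetate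
Product: 7 ethyl (2S)-2-[4-(1,3-dibenzyloxypropan-2-yloxy)-3-methoxyphenyl]-2-hydroxyacetate
Conditions: RuCl[(R,R)-TsDPEN](p-cymene) (1 mol%), HCO2H/Et3N (5:2), DMF, 25 °C
Reagents that add atoms: none
Why: Asymmetric transfer hydrogenation of an aryl α-keto ester, in which the aryl group should take the CH/π site under the η6-arene so that the (R,R) catalyst delivers hydride to the Re face and sets C7 as S (the descriptor is opposite to the acetophenone case only because CO2Et outranks aryl); the sense is to be confirmed by chiral HPLC before material is carried on.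

**Step 4**
Reactants: 7 ethyl (2S)-2-[4-(1,3-dibenzyloxypropan-2-yloxy)-3-methoxyphenyl]-2-hydroxyacetate
Product: 8 (2S)-2-[4-(1,3-dibenzyloxypropan-2-yloxy)-3-methoxyphenyl]-2-hydroxyacetic acid
Conditions: LiOH·H2O, THF/H2O, 0 °C; then 1 M HCl to pH 3
Reagents that add atoms: lithium hydroxide, [Li+].[OH-]
Why: Ester saponification of an α-hydroxy ester is fast at 0 °C, and the resulting carboxylate resists α-deprotonation, so C7 should keep its configuration (hydrolysis is done before silylation for this reason).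

**Step 5**
Reactants: 8 (2S)-2-[4-(1,3-dibenzyloxypropan-2-yloxy)-3-methoxyphenyl]-2-hydroxyacetic acid
Product: 10 (2S)-2-(tert-butyldimethylsilyloxy)-2-[4-(1,3-dibenzyloxypropan-2-yloxy)-3-methoxyphenyl]acetic acid, via bis-silyl derivative 9 (not isolated)
Conditions: TBSCl (2.5 equiv), imidazole, DMF, 25 °C; then K2CO3, MeOH/THF/H2O, 0 °C; 1 M HCl to pH 4
Reagents that add atoms: tert-butyldimethylsilyl chloride, CC(C)(C)[Si](C)(C)Cl
Why: Silylation of both the hydroxyl and the carboxyl group followed by selective solvolysis of the much more labile silyl ester leaves the secondary benzylic silyl ether and does not touch C7.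

**Step 6**
Reactants: 10 (2S)-2-(tert-butyldimethylsilyloxy)-2-[4-(1,3-dibenzyloxypropan-2-yloxy)-3-methoxyphenyl]acetic acid; 11 4-allyl-2,6-dimethoxyphenol
Product: 12 4-allyl-2,6-dimethoxyphenyl (2S)-2-(tert-butyldimethylsilyloxy)-2-[4-(1,3-dibenzyloxypropan-2-yloxy)-3-methoxyphenyl]acetate
Conditions: EDC·HCl, DMAP (0.1 equiv), CH2Cl2, 0 °C → 25 °C
Reagents that add atoms: none
Why: Steglich esterification, in which the acylpyridinium ion transfers the acyl group to the hindered phenol, with catalytic DMAP and low temperature chosen to limit α-epimerisation of the activated acyl species.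

**Step 7**
Reactants: 12 4-allyl-2,6-dimethoxyphenyl (2S)-2-(tert-butyldimethylsilyloxy)-2-[4-(1,3-dibenzyloxypropan-2-yloxy)-3-methoxyphenyl]acetate
Product: 13 tert-butyl{[(1S)-2-(4-allyl-2,6-dimethoxyphenoxy)-1-[4-(1,3-dibenzyloxypropan-2-yloxy)-3-methoxyphenyl]prop-2-en-1-yl]oxy}dimethylsilane
Conditions: Cp2TiMe2 (3 equiv), toluene/THF, 70 °C, dark; chromatography on basic Al2O3
Reagents that add atoms: dimethyltitanocene (Cp2TiMe2), C[Ti+2]C.c1cc[cH-]c1.c1cc[cH-]c1
Why: Petasis methylenation, in which thermally formed Cp2Ti=CH2 adds [2+2] to the ester carbonyl and cycloreverts to the enol ether and Cp2Ti=O; aryl esters are classical substrates for titanium methylidenes, the reagent is non-basic so C7 is retained, and the allyl group undergoes only degenerate methylene exchange.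

**Step 8**
Reactants: 13 tert-butyl{[(1S)-2-(4-allyl-2,6-dimethoxyphenoxy)-1-[4-(1,3-dibenzyloxypropan-2-yloxy)-3-methoxyphenyl]prop-2-en-1-yl]oxy}dimethylsilane
Product: 15 (2R,3S)-3-(tert-butyldimethylsilyloxy)-3-[4-(1,3-dibenzyloxypropan-2-yloxy)-3-methoxyphenyl]-2-[4-(3-hydroxypropyl)-2,6-dimethoxyphenoxy]propan-1-ol, via bis(9-BBN) adduct 14 (not isolated)
Conditions: 9-BBN (3.5 equiv), THF, 0 °C → 25 °C; then 30% H2O2, aq NaOAc, THF/EtOH, 0 °C → 25 °C
Reagents that add atoms: hydrogen peroxide, OO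
Why: Proposed new method: 9-BBN adds through the four-centre syn transition state to both terminal alkenes, boron going to the unsubstituted carbon each time (C9 of the enol ether, where steric demand and the polarisation by oxygen agree, and the terminus of the allyl group), and buffered peroxide then replaces each C–B bond by C–OH with retention; no ring is closed. The closest known reaction types are the anti-selective 9-BBN hydroboration of 1,1-disubstituted allylic ethers and the hydroboration–oxidation of 1,1-disubstituted enol ethers such as exo-methylene sugar derivatives, whereas an acyclic 1-aryloxyvinyl carbinol ether has not been examined. The new C8 stereocentre is set by 1,2-induction from C7: in the reactive conformer the C7 hydrogen lies inside, toward C9 and the bulky borane, ring A stands anti to the incoming B–H and the silyloxy group points outward, so hydrogen reaches the C8 face that gives the 7,8-anti (erythro, 7S,8R) product. The step needs regioselectivity (secured by the terminal position of both alkenes and the size of 9-BBN), facial selectivity (secured by the C7 silyl ether and allylic strain against the C8 aryloxy group) and survival of the β-aryloxyalkylborane, for which the weakly Lewis-acidic 9-BBN, a temperature not above 25 °C and immediate buffered oxidation are chosen to suppress syn β-elimination of boron aryloxide.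

**Step 9**
Reactants: 15 (2R,3S)-3-(tert-butyldimethylsilyloxy)-3-[4-(1,3-dibenzyloxypropan-2-yloxy)-3-methoxyphenyl]-2-[4-(3-hydroxypropyl)-2,6-dimethoxyphenoxy]propan-1-ol
Product: 16 (1S,2R)-1-[4-(1,3-dibenzyloxypropan-2-yloxy)-3-methoxyphenyl]-2-[4-(3-hydroxypropyl)-2,6-dimethoxyphenoxy]propane-1,3-diol
Conditions: Bu4NF, AcOH (1:1), THF, 0 °C → 25 °C
Reagents that add atoms: none
Why: Fluoride-induced desilylation driven by the Si–F bond, buffered with acetic acid so that the medium stays near neutral and neither stereocentre nor any ether is affected.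

**Step 10**
Reactants: 16 (1S,2R)-1-[4-(1,3-dibenzyloxypropan-2-yloxy)-3-methoxyphenyl]-2-[4-(3-hydroxypropyl)-2,6-dimethoxyphenoxy]propane-1,3-diol
Product: 17 (1S,2R)-1-[4-(1,3-dihydroxypropan-2-yloxy)-3-methoxyphenyl]-2-[4-(3-hydroxypropyl)-2,6-dimethoxyphenoxy]propane-1,3-diol (CNP0324330.1)
Conditions: H2 (1 atm), 10% Pd/C, EtOAc/EtOH, 25 °C
Reagents that add atoms: none
Why: Catalytic hydrogenolysis of the two primary benzyl ethers under neutral conditions, where the free secondary benzylic C7–OH and the aryl alkyl ethers are cleaved much more slowly, so stopping after uptake of two equivalents of hydrogen should give the target.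

**Compound list**
1 | 4-bromo-2-methoxyphenol | COc1cc(Br)ccc1O | starting material
2 | 1,3-dibenzyloxypropan-2-ol | OC(COCc1ccccc1)COCc1ccccc1 | starting material
3 | 4-bromo-1-(1,3-dibenzyloxypropan-2-yloxy)-2-methoxybenzene | COc1cc(Br)ccc1OC(COCc1ccccc1)COCc1ccccc1 | intermediate
4 | diethyl oxalate | CCOC(=O)C(=O)OCC | starting material
5 | [4-(1,3-dibenzyloxypropan-2-yloxy)-3-methoxyphenyl]magnesium bromide | COc1cc([Mg]Br)ccc1OC(COCc1ccccc1)COCc1ccccc1 | intermediate
6 | ethyl 2-[4-(1,3-dibenzyloxypropan-2-yloxy)-3-methoxyphenyl]-2-oxoacetate | CCOC(=O)C(=O)c1ccc(OC(COCc2ccccc2)COCc2ccccc2)c(OC)c1 | intermediate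
7 | ethyl (2S)-2-[4-(1,3-dibenzyloxypropan-2-yloxy)-3-methoxyphenyl]-2-hydroxyacetate | CCOC(=O)[C@@H](O)c1ccc(OC(COCc2ccccc2)COCc2ccccc2)c(OC)c1 | intermediate
8 | (2S)-2-[4-(1,3-dibenzyloxypropan-2-yloxy)-3-methoxyphenyl]-2-hydroxyacetic acid | OC(=O)[C@@H](O)c1ccc(OC(COCc2ccccc2)COCc2ccccc2)c(OC)c1 | intermediate
9 | tert-butyldimethylsilyl (2S)-2-(tert-butyldimethylsilyloxy)-2-[4-(1,3-dibenzyloxypropan-2-yloxy)-3-methoxyphenyl]acetate | CC(C)(C)[Si](C)(C)OC(=O)[C@@H](O[Si](C)(C)C(C)(C)C)c1ccc(OC(COCc2ccccc2)COCc2ccccc2)c(OC)c1 | intermediate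
10 | (2S)-2-(tert-butyldimethylsilyloxy)-2-[4-(1,3-dibenzyloxypropan-2-yloxy)-3-methoxyphenyl]acetic acid | OC(=O)[C@@H](O[Si](C)(C)C(C)(C)C)c1ccc(OC(COCc2ccccc2)COCc2ccccc2)c(OC)c1 | intermediate
11 | 4-allyl-2,6-dimethoxyphenol | C=CCc1cc(OC)c(O)c(OC)c1 | starting material
12 | 4-allyl-2,6-dimethoxyphenyl (2S)-2-(tert-butyldimethylsilyloxy)-2-[4-(1,3-dibenzyloxypropan-2-yloxy)-3-methoxyphenyl]acetate | C=CCc1cc(OC)c(OC(=O)[C@@H](O[Si](C)(C)C(C)(C)C)c2ccc(OC(COCc3ccccc3)COCc3ccccc3)c(OC)c2)c(OC)c1 | intermediate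
13 | tert-butyl{[(1S)-2-(4-allyl-2,6-dimethoxyphenoxy)-1-[4-(1,3-dibenzyloxypropan-2-yloxy)-3-methoxyphenyl]prop-2-en-1-yl]oxy}dimethylsilane | C=C(Oc1c(OC)cc(CC=C)cc1OC)[C@@H](O[Si](C)(C)C(C)(C)C)c1ccc(OC(COCc2ccccc2)COCc2ccccc2)c(OC)c1 | intermediate
14 | bis(9-BBN) adduct of 13, with 9-borabicyclo[3.3.1]nonan-9-yl groups on C9 and on the terminal carbon of the ring B propyl chain, (7S,8R) | C(B1C2CCCC1CCC2)[C@@H](Oc1c(OC)cc(CCCB2C3CCCC2CCC3)cc1OC)[C@@H](O[Si](C)(C)C(C)(C)C)c1ccc(OC(COCc2ccccc2)COCc2ccccc2)c(OC)c1 | intermediate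
15 | (2R,3S)-3-(tert-butyldimethylsilyloxy)-3-[4-(1,3-dibenzyloxypropan-2-yloxy)-3-methoxyphenyl]-2-[4-(3-hydroxypropyl)-2,6-dimethoxyphenoxy]propan-1-ol | OC[C@@H](Oc1c(OC)cc(CCCO)cc1OC)[C@@H](O[Si](C)(C)C(C)(C)C)c1ccc(OC(COCc2ccccc2)COCc2ccccc2)c(OC)c1 | intermediate
16 | (1S,2R)-1-[4-(1,3-dibenzyloxypropan-2-yloxy)-3-methoxyphenyl]-2-[4-(3-hydroxypropyl)-2,6-dimethoxyphenoxy]propane-1,3-diol | OC[C@@H](Oc1c(OC)cc(CCCO)cc1OC)[C@@H](O)c1ccc(OC(COCc2ccccc2)COCc2ccccc2)c(OC)c1 | intermediate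
17 | (1S,2R)-1-[4-(1,3-dihydroxypropan-2-yloxy)-3-methoxyphenyl]-2-[4-(3-hydroxypropyl)-2,6-dimethoxyphenoxy]propane-1,3-diol | COc1cc([C@H](O)[C@@H](CO)Oc2c(OC)cc(CCCO)cc2OC)ccc1OC(CO)CO | target

**Totals**
Total step count: 10. Longest linear sequence: 10 steps (from 1 and 2 to 17); 4 enters at step 2 and 11 at step 6.

**Steps most likely to fail**

In the fallback texts ArA stands for 4-(1,3-dibenzyloxypropan-2-yloxy)-3-methoxyphenyl.

*Step 8.* Hydroboration of the hindered 1-aryloxyvinyl group may be slow, and any heating would bring on syn β-elimination of boron aryloxide and loss of ring B. The facial bias from C7 may also be too small with an aryloxy group on C8, giving erythro/threo mixtures. The fallback is an auxiliary-controlled syn aldol reaction followed by inversion at C7. It sets out from bromide 3 and phenol 11 and comes back at triol 16.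
- Grignard reagent 5 from 3 is formylated with DMF to the aldehyde ArA–CHO F1.
- Phenol 11 is alkylated (K2CO3, acetone) with (S)-4-benzyl-3-(bromoacetyl)oxazolidin-2-one to the imide (4S)-4-benzyl-3-[2-(4-allyl-2,6-dimethoxyphenoxy)acetyl]oxazolidin-2-one F2.
- Bu2BOTf and iPr2NEt (CH2Cl2, −78 °C) convert F2 into its Z dibutylboron enolate F3. This adds to F1 in an Evans aldol reaction and, after buffered H2O2 work-up, should give the syn adduct (4S)-4-benzyl-3-[(2S,3R)-2-(4-allyl-2,6-dimethoxyphenoxy)-3-ArA-3-hydroxypropanoyl]oxazolidin-2-one F4. C8 then has its final arrangement and C7 is still R.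
- LiBH4 (THF/MeOH, 0 °C) removes the auxiliary to give the threo diol (1R,2R)-2-(4-allyl-2,6-dimethoxyphenoxy)-1-ArA-propane-1,3-diol F5.
- TBSCl and imidazole silylate the primary hydroxyl to give (1R,2R)-2-(4-allyl-2,6-dimethoxyphenoxy)-3-(tert-butyldimethylsilyloxy)-1-ArA-propan-1-ol F6.
- A Mitsunobu reaction with 4-nitrobenzoic acid (PPh3, DIAD) inverts C7 to give (1S,2R)-2-(4-allyl-2,6-dimethoxyphenoxy)-3-(tert-butyldimethylsilyloxy)-1-ArA-propyl 4-nitrobenzoate F7.
- 9-BBN hydroborates the allyl group to the B-alkyl-9-BBN adduct of F7 F8, and H2O2/NaOAc gives (1S,2R)-3-(tert-butyldimethylsilyloxy)-2-[4-(3-hydroxypropyl)-2,6-dimethoxyphenoxy]-1-ArA-propyl 4-nitrobenzoate F9.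
- K2CO3 in MeOH cleaves the ester to (1S,2R)-3-(tert-butyldimethylsilyloxy)-2-[4-(3-hydroxypropyl)-2,6-dimethoxyphenoxy]-1-ArA-propan-1-ol F10, and Bu4NF gives 16, which goes on to step 10.

*Step 7.* Steric congestion around the ester carbonyl may leave the methylenation incomplete, and the acid-labile enol ether may hydrolyse during isolation. The fallback forms the enol ether C–O bond by cross-coupling instead of carbonyl methylenation. It sets out from acid 10 and comes back at enol ether 13.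
- Coupling of 10 with MeNHOMe·HCl (EDC·HCl, N-methylmorpholine) gives the Weinreb amide (2S)-2-(tert-butyldimethylsilyloxy)-2-ArA-N-methoxy-N-methylacetamide F11.
- MeMgBr (THF, 0 °C) gives the methyl ketone (1S)-1-(tert-butyldimethylsilyloxy)-1-ArA-propan-2-one F12.
- KN(SiMe3)2 added at −78 °C to a mixture of F12 and PhNTf2 should deprotonate the methyl group, away from the silyloxy-bearing carbon, and give the enol triflate (3S)-3-(tert-butyldimethylsilyloxy)-3-ArA-prop-1-en-2-yl trifluoromethanesulfonate F13.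
- Pd-catalysed C–O coupling of F13 with phenol 11 (Pd2(dba)3, t-BuXPhos, K3PO4, toluene, 80 °C) gives 13.

*Step 6.* Acylation of the di-ortho-substituted phenol may be slow, which gives the activated acyl species time to enolise and erodes the configuration at C7; rearrangement to the N-acylurea may also compete. The fallback forms the ester bond before the stereocentre exists. It sets out from keto ester 6 and comes back at aryl ester 12.
- LiOH saponification of 6 gives the keto acid 2-ArA-2-oxoacetic acid F14.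
- With no stereocentre at risk, the coupling with 11 can be forced (EDC·HCl, DMAP 1 equiv, CH2Cl2, 40 °C) to give the aryl keto ester 4-allyl-2,6-dimethoxyphenyl 2-ArA-2-oxoacetate F15.
- Asymmetric transfer hydrogenation under the conditions of step 3 gives 4-allyl-2,6-dimethoxyphenyl (2S)-2-ArA-2-hydroxyacetate F16.
- TBSOTf and 2,6-lutidine (CH2Cl2, −78 °C) give 12.

**Further compounds**
F1 | step 8 | 4-(1,3-dibenzyloxypropan-2-yloxy)-3-methoxybenzaldehyde | COc1cc(C=O)ccc1OC(COCc1ccccc1)COCc1ccccc1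
F2 | step 8 | (4S)-4-benzyl-3-[2-(4-allyl-2,6-dimethoxyphenoxy)acetyl]oxazolidin-2-one | C=CCc1cc(OC)c(OCC(=O)N2[C@@H](Cc3ccccc3)COC2=O)c(OC)c1
F3 | step 8 | (4S)-4-benzyl-3-[(Z)-2-(4-allyl-2,6-dimethoxyphenoxy)-1-(dibutylboryloxy)ethenyl]oxazolidin-2-one | CCCCB(CCCC)O/C(=C\Oc1c(OC)cc(CC=C)cc1OC)N1[C@@H](Cc2ccccc2)COC1=O
F4 | step 8 | (4S)-4-benzyl-3-[(2S,3R)-2-(4-allyl-2,6-dimethoxyphenoxy)-3-[4-(1,3-dibenzyloxypropan-2-yloxy)-3-methoxyphenyl]-3-hydroxypropanoyl]oxazolidin-2-one | O=C(N1[C@@H](Cc2ccccc2)COC1=O)[C@@H](Oc1c(OC)cc(CC=C)cc1OC)[C@H](O)c1ccc(OC(COCc2ccccc2)COCc2ccccc2)c(OC)c1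
F5 | step 8 | (1R,2R)-2-(4-allyl-2,6-dimethoxyphenoxy)-1-[4-(1,3-dibenzyloxypropan-2-yloxy)-3-methoxyphenyl]propane-1,3-diol | OC[C@@H](Oc1c(OC)cc(CC=C)cc1OC)[C@H](O)c1ccc(OC(COCc2ccccc2)COCc2ccccc2)c(OC)c1
F6 | step 8 | (1R,2R)-2-(4-allyl-2,6-dimethoxyphenoxy)-3-(tert-butyldimethylsilyloxy)-1-[4-(1,3-dibenzyloxypropan-2-yloxy)-3-methoxyphenyl]propan-1-ol | CC(C)(C)[Si](C)(C)OC[C@@H](Oc1c(OC)cc(CC=C)cc1OC)[C@H](O)c1ccc(OC(COCc2ccccc2)COCc2ccccc2)c(OC)c1
F7 | step 8 | (1S,2R)-2-(4-allyl-2,6-dimethoxyphenoxy)-3-(tert-butyldimethylsilyloxy)-1-[4-(1,3-dibenzyloxypropan-2-yloxy)-3-methoxyphenyl]propyl 4-nitrobenzoate | CC(C)(C)[Si](C)(C)OC[C@@H](Oc1c(OC)cc(CC=C)cc1OC)[C@@H](OC(=O)c1ccc(cc1)[N+](=O)[O-])c1ccc(OC(COCc2ccccc2)COCc2ccccc2)c(OC)c1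
F8 | step 8 | B-alkyl-9-BBN adduct of F7 (9-borabicyclo[3.3.1]nonan-9-yl group on the terminal carbon of the ring B propyl chain) | CC(C)(C)[Si](C)(C)OC[C@@H](Oc1c(OC)cc(CCCB2C3CCCC2CCC3)cc1OC)[C@@H](OC(=O)c1ccc(cc1)[N+](=O)[O-])c1ccc(OC(COCc2ccccc2)COCc2ccccc2)c(OC)c1
F9 | step 8 | (1S,2R)-3-(tert-butyldimethylsilyloxy)-1-[4-(1,3-dibenzyloxypropan-2-yloxy)-3-methoxyphenyl]-2-[4-(3-hydroxypropyl)-2,6-dimethoxyphenoxy]propyl 4-nitrobenzoate | CC(C)(C)[Si](C)(C)OC[C@@H](Oc1c(OC)cc(CCCO)cc1OC)[C@@H](OC(=O)c1ccc(cc1)[N+](=O)[O-])c1ccc(OC(COCc2ccccc2)COCc2ccccc2)c(OC)c1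
F10 | step 8 | (1S,2R)-3-(tert-butyldimethylsilyloxy)-1-[4-(1,3-dibenzyloxypropan-2-yloxy)-3-methoxyphenyl]-2-[4-(3-hydroxypropyl)-2,6-dimethoxyphenoxy]propan-1-ol | CC(C)(C)[Si](C)(C)OC[C@@H](Oc1c(OC)cc(CCCO)cc1OC)[C@@H](O)c1ccc(OC(COCc2ccccc2)COCc2ccccc2)c(OC)c1
F11 | step 7 | (2S)-2-(tert-butyldimethylsilyloxy)-2-[4-(1,3-dibenzyloxypropan-2-yloxy)-3-methoxyphenyl]-N-methoxy-N-methylacetamide | CON(C)C(=O)[C@@H](O[Si](C)(C)C(C)(C)C)c1ccc(OC(COCc2ccccc2)COCc2ccccc2)c(OC)c1
F12 | step 7 | (1S)-1-(tert-butyldimethylsilyloxy)-1-[4-(1,3-dibenzyloxypropan-2-yloxy)-3-methoxyphenyl]propan-2-one | CC(=O)[C@@H](O[Si](C)(C)C(C)(C)C)c1ccc(OC(COCc2ccccc2)COCc2ccccc2)c(OC)c1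
F13 | step 7 | (3S)-3-(tert-butyldimethylsilyloxy)-3-[4-(1,3-dibenzyloxypropan-2-yloxy)-3-methoxyphenyl]prop-1-en-2-yl trifluoromethanesulfonate | C=C(OS(=O)(=O)C(F)(F)F)[C@@H](O[Si](C)(C)C(C)(C)C)c1ccc(OC(COCc2ccccc2)COCc2ccccc2)c(OC)c1
F14 | step 6 | 2-[4-(1,3-dibenzyloxypropan-2-yloxy)-3-methoxyphenyl]-2-oxoacetic acid | OC(=O)C(=O)c1ccc(OC(COCc2ccccc2)COCc2ccccc2)c(OC)c1
F15 | step 6 | 4-allyl-2,6-dimethoxyphenyl 2-[4-(1,3-dibenzyloxypropan-2-yloxy)-3-methoxyphenyl]-2-oxoacetate | C=CCc1cc(OC)c(OC(=O)C(=O)c2ccc(OC(COCc3ccccc3)COCc3ccccc3)c(OC)c2)c(OC)c1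
F16 | step 6 | 4-allyl-2,6-dimethoxyphenyl (2S)-2-[4-(1,3-dibenzyloxypropan-2-yloxy)-3-methoxyphenyl]-2-hydroxyacetate | C=CCc1cc(OC)c(OC(=O)[C@@H](O)c2ccc(OC(COCc3ccccc3)COCc3ccccc3)c(OC)c2)c(OC)c1
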